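**Plan**

- Cuts: the two quinone C=O groups go back to aryl methyl ethers; the exocyclic C3=C1′ alkene of the lactone is cut as a phosphonate olefination; the lactone bonds C4–C5 and O1–C6 are cut together; the aryl–CH2 bond and the terminal C=C of a farnesyl chain are cut last.
- Enabling feature: in the δ-lactone ring (O1, C2, C3, C4, C5, C6) the array C5H2–C6H(O1)–C7Me2(OH) is a 2,3-epoxy alcohol in disguise (C5 bearing a sulfonate, C6–C7 an oxirane), and O1–C2–C3–C4 is a propanoate with a carbanion at C4. A C,O-dinucleophile can therefore add across a 1,2-dielectrophile as a formal [4+2] annulation.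
- Forward order: aryl bromide + farnesyl bromide → terminal oxirane → C10 aldehyde (chain half); prenol → (S)-epoxy tosylate → lactone ring by the annulation → C3 phosphonate (ring half); olefination joins the halves; the quinone ring is unmasked last.
- Stereochemistry: C6 comes from the Sharpless epoxidation of prenol (L-(+)-tartrate) and is inverted once, stereospecifically, in the annulation to give (R). The (Z)-alkylidene comes from a Still–Gennari-type olefination. Both chain (E)-alkenes are bought with farnesyl bromide.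

Key step: step 5

Remark: 1-bromo-2,5-dimethoxy-3-methylbenzene 1 is taken as a purchasable aryl bromide; the quinone is carried as its hydroquinone dimethyl ether until step 8.

**Route**

Step 1
Reactants: 1 1-bromo-2,5-dimethoxy-3-methylbenzene; 2 (2E,6E)-farnesyl bromide
Product: 4 farnesyl arene 2-[(2E,6E)-3,7,11-trimethyldodeca-2,6,10-trien-1-yl]-1,4-dimethoxy-6-methylbenzene, via aryllithium 3 (not isolated)
Conditions: n-BuLi, THF, −78 °C; CuBr·SMe2 (10 mol%), then 2, −78 °C to rt
Reagents that add atoms: none
Why: Bromine–lithium exchange followed by copper-catalysed SN2 allylation of the aryllithium with the primary allylic bromide should join ring and chain at the former C–Br carbon with retention of both (E)-alkenes; no stereocentre is formed.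

Step 2
Reactants: 4 farnesyl arene
Product: 6 racemic terminal epoxide 3-[(3E,7E)-9-(2,5-dimethoxy-3-methylphenyl)-3,7-dimethylnona-3,7-dien-1-yl]-2,2-dimethyloxirane, via bromohydrin 5 (not isolated)
Conditions: NBS, THF/H2O (3:1), 0 °C; then K2CO3, MeOH, rt
Reagents that add atoms: water O
Why: Bromohydrin formation in aqueous THF should occur preferentially at the terminal, least hindered trisubstituted alkene (water attacks the tertiary carbon), and intramolecular Williamson closure then gives the oxirane, whose stereocentre is formed racemic and is destroyed in step 3.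

Step 3
Reactants: 6 racemic terminal epoxide
Product: 7 (4E,8E)-10-(2,5-dimethoxy-3-methylphenyl)-4,8-dimethyldeca-4,8-dienal
Conditions: HIO4·2H2O, THF/Et2O, 0 °C to rt
Reagents that add atoms: none
Why: Periodic acid should hydrolyse the oxirane and cleave the resulting 1,2-diol in one pot (glycol cleavage), giving the aldehyde and acetone without touching the remaining alkenes; no stereocentre is involved.

Step 4
Reactants: 8 3-methylbut-2-en-1-ol (prenol)
Product: 10 (S)-(3,3-dimethyloxiran-2-yl)methyl 4-methylbenzenesulfonate, via (S)-epoxy alcohol 9 (not isolated)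
Conditions: Ti(OiPr)4 (5 mol%), L-(+)-diisopropyl tartrate (7 mol%), t-BuOOH, 4 Å MS, CH2Cl2, −20 °C; then P(OMe)3; then TsCl, Et3N, DMAP (cat.), −10 °C
Reagents that add atoms: tert-butyl hydroperoxide CC(C)(C)OO; 4-methylbenzenesulfonyl chloride Cc1ccc(cc1)S(Cl)(=O)=O
Why: Sharpless asymmetric epoxidation with the L-(+)-tartrate/Ti(OiPr)4 catalyst should deliver oxygen to the face that gives the (S)-oxirane carbon (catalyst control), and in situ sulfonylation captures the volatile, water-soluble epoxy alcohol as a crystallisable tosylate.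

Step 5
Reactants: 10 (S)-epoxy tosylate; 11 3-bromopropanoic acid
Product: 16 (6R)-6-[2-(triethylsilyloxy)propan-2-yl]oxan-2-one, via lithium 3-lithiopropanoate 12 (not isolated), via its lithium dialkylcuprate 13 (not isolated), via lithium epoxy carboxylate 14 (not isolated), via lactone tertiary alkoxide 15 (not isolated)
Conditions: 11 (2.2 equiv), n-BuLi (2.2 equiv), THF, −78 °C; LiC10H8 (lithium naphthalenide, 4.4 equiv), −78 °C; CuBr·SMe2 (1.1 equiv), −78 to −40 °C; 10 (1.0 equiv), −40 to 0 °C; then DMPU, 50 °C; then Et3SiCl, 0 °C to rt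
Reagents that add atoms: chlorotriethylsilane CC[Si](Cl)(CC)CC
Why: The cuprate carbon of 13 displaces the primary tosylate of 10 by SN2 (copper-mediated alkyl–alkyl coupling), forming C4–C5 and leaving the oxirane intact; the tethered lithium carboxylate of 14 then opens the oxirane at its secondary carbon by intramolecular SN2 attack, forming O1–C6 and unveiling the tertiary alkoxide, which Et3SiCl caps. The closest known reaction types are the C1-alkylation of 2,3-epoxy sulfonates by lithium dialkylcuprates, the use of lithium 3-lithiopropanoate as a propanoate homoenolate, and the lactonisation of epoxy carboxylates; together they amount to a formal [4+2] annulation of a C,O-dinucleophile with a 1,2-dielectrophile. The only ring closed is the δ-lactone, by a 6-exo-tet closure. C6 is the only stereocentre: its (R) configuration follows from the (S)-oxirane carbon set in step 4, inverted stereospecifically by backside attack of the carboxylate (substrate control, no new induction needed). The step needs chemoselectivity (sulfonate carbon before oxirane), secured by the soft cuprate at low temperature and by the hindered oxirane termini, and regioselectivity (C6 over the tertiary C7), secured by the basic, acid-free SN2 conditions and the preference for the six-membered over the seven-membered ring.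

Step 6
Reactants: 16 silyl-protected lactone
Product: 19 bis(2,2,2-trifluoroethyl) {(6R)-2-oxo-6-[2-(triethylsilyloxy)propan-2-yl]oxan-3-yl}phosphonate (both C3 epimers), via lithium enolate 17 (not isolated), via enol phosphate 18 (not isolated)
Conditions: LiN(iPr)2 (1.1 equiv), THF, −78 °C; ClP(O)(OCH2CF3)2, −78 to 0 °C; then LiN(iPr)2 (2.2 equiv), −78 °C to rt; AcOH
Reagents that add atoms: bis(2,2,2-trifluoroethyl) phosphorochloridate O=P(Cl)(OCC(F)(F)F)OCC(F)(F)F
Why: O-Phosphorylation of the lactone enolate followed by base-induced 1,3 oxygen-to-carbon phosphoryl migration (enol phosphate to phosphonate rearrangement) should give the Still–Gennari-type cyclic phosphonate; the new C3 centre is an inconsequential epimer mixture because it becomes sp2 in step 7.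

Step 7
Reactants: 19 lactone phosphonate; 7 C10 aldehyde
Product: 22 (3Z,6R)-3-[(4E,8E)-10-(2,5-dimethoxy-3-methylphenyl)-4,8-dimethyldeca-4,8-dien-1-ylidene]-6-(2-hydroxypropan-2-yl)oxan-2-one, via potassium phosphonate carbanion 20 (not isolated), via silyl ether 21 (not isolated)
Conditions: KN(SiMe3)2, 18-crown-6, THF, −78 °C; then 7, −78 °C; then HF·pyridine, THF/pyridine, 0 °C to rt
Reagents that add atoms: none
Why: In this Still–Gennari variant of the Horner–Wadsworth–Emmons olefination the electron-poor bis(trifluoroethyl) phosphonate makes the kinetically preferred adduct collapse before it can equilibrate, which should place the alkyl chain cis to the lactone carbonyl ((Z)-alkylidene), and HF·pyridine then cleaves the triethylsilyl ether without affecting lactone or alkenes; no stereocentre is created.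

Step 8
Reactants: 22 dimethoxyarene lactone
Product: 23 target quinone 2-[(2E,6E,10Z)-10-[(6R)-6-(2-hydroxypropan-2-yl)-2-oxooxan-3-ylidene]-3,7-dimethyldeca-2,6-dien-1-yl]-6-methylcyclohexa-2,5-diene-1,4-dione
Conditions: (NH4)2Ce(NO3)6, MeCN/H2O (2:1), 0 °C
Reagents that add atoms: water O
Why: Oxidative demethylation of the hydroquinone dimethyl ether (two one-electron oxidations, addition of water, loss of methanol) should give the 1,4-benzoquinone under conditions that isolated trisubstituted alkenes, the alkylidene lactone and the tertiary alcohol tolerate; no stereocentre is touched.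

**Compound list**

1 | 1-bromo-2,5-dimethoxy-3-methylbenzene | COc1cc(C)c(OC)c(Br)c1 | starting material
2 | (2E,6E)-farnesyl bromide | BrC/C=C(\C)CC/C=C(\C)CCC=C(C)C | starting material
3 | (2,5-dimethoxy-3-methylphenyl)lithium | COc1cc(C)c(OC)c([Li])c1 | intermediate
4 | 2-[(2E,6E)-3,7,11-trimethyldodeca-2,6,10-trien-1-yl]-1,4-dimethoxy-6-methylbenzene | COc1cc(C)c(OC)c(C/C=C(\C)CC/C=C(\C)CCC=C(C)C)c1 | intermediate
5 | (6E,10E)-3-bromo-12-(2,5-dimethoxy-3-methylphenyl)-2,6,10-trimethyldodeca-6,10-dien-2-ol (racemic) | COc1cc(C)c(OC)c(C/C=C(\C)CC/C=C(\C)CCC(Br)C(C)(C)O)c1 | intermediate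
6 | 3-[(3E,7E)-9-(2,5-dimethoxy-3-methylphenyl)-3,7-dimethylnona-3,7-dien-1-yl]-2,2-dimethyloxirane (racemic) | COc1cc(C)c(OC)c(C/C=C(\C)CC/C=C(\C)CCC2OC2(C)C)c1 | intermediate
7 | (4E,8E)-10-(2,5-dimethoxy-3-methylphenyl)-4,8-dimethyldeca-4,8-dienal | COc1cc(C)c(OC)c(C/C=C(\C)CC/C=C(\C)CCC=O)c1 | intermediate
8 | 3-methylbut-2-en-1-ol | CC(C)=CCO | starting material
9 | (S)-(3,3-dimethyloxiran-2-yl)methanol | OC[C@@H]1OC1(C)C | intermediate
10 | (S)-(3,3-dimethyloxiran-2-yl)methyl 4-methylbenzenesulfonate | Cc1ccc(cc1)S(=O)(=O)OC[C@@H]1OC1(C)C | intermediate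
11 | 3-bromopropanoic acid | OC(=O)CCBr | starting material
12 | lithium 3-lithiopropanoate | [Li+].[O-]C(=O)CC[Li] | intermediate
13 | trilithium bis(2-carboxylatoethyl)cuprate | [Li+].[Li+].[Li+].[O-]C(=O)CC[Cu-]CCC([O-])=O | intermediate
14 | lithium 4-[(2S)-3,3-dimethyloxiran-2-yl]butanoate | [Li+].[O-]C(=O)CCC[C@@H]1OC1(C)C | intermediate
15 | lithium 2-[(2R)-6-oxooxan-2-yl]propan-2-olate | O=C1CCC[C@H](C(C)(C)[O-])O1.[Li+] | intermediate
16 | (6R)-6-[2-(triethylsilyloxy)propan-2-yl]oxan-2-one | O=C1CCC[C@H](C(C)(C)O[Si](CC)(CC)CC)O1 | intermediate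
17 | lithium enolate of 16 | [Li+].[O-]C1=CCC[C@H](C(C)(C)O[Si](CC)(CC)CC)O1 | intermediate
18 | (2R)-2-[2-(triethylsilyloxy)propan-2-yl]-3,4-dihydro-2H-pyran-6-yl bis(2,2,2-trifluoroethyl) phosphate | O=P(OCC(F)(F)F)(OCC(F)(F)F)OC1=CCC[C@H](C(C)(C)O[Si](CC)(CC)CC)O1 | intermediate
19 | bis(2,2,2-trifluoroethyl) {(6R)-2-oxo-6-[2-(triethylsilyloxy)propan-2-yl]oxan-3-yl}phosphonate (C3 epimers) | O=C1C(P(=O)(OCC(F)(F)F)OCC(F)(F)F)CC[C@H](C(C)(C)O[Si](CC)(CC)CC)O1 | intermediate
20 | potassium salt of phosphonate 19 | [K+].[O-]C1=C(P(=O)(OCC(F)(F)F)OCC(F)(F)F)CC[C@H](C(C)(C)O[Si](CC)(CC)CC)O1 | intermediate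
21 | (3Z,6R)-3-[(4E,8E)-10-(2,5-dimethoxy-3-methylphenyl)-4,8-dimethyldeca-4,8-dien-1-ylidene]-6-[2-(triethylsilyloxy)propan-2-yl]oxan-2-one | COc1cc(C)c(OC)c(C/C=C(\C)CC/C=C(\C)CC/C=C2/CC[C@H](C(C)(C)O[Si](CC)(CC)CC)OC2=O)c1 | intermediate
22 | (3Z,6R)-3-[(4E,8E)-10-(2,5-dimethoxy-3-methylphenyl)-4,8-dimethyldeca-4,8-dien-1-ylidene]-6-(2-hydroxypropan-2-yl)oxan-2-one | COc1cc(C)c(OC)c(C/C=C(\C)CC/C=C(\C)CC/C=C2/CC[C@H](C(C)(C)O)OC2=O)c1 | intermediate
23 | 2-[(2E,6E,10Z)-10-[(6R)-6-(2-hydroxypropan-2-yl)-2-oxooxan-3-ylidene]-3,7-dimethyldeca-2,6-dien-1-yl]-6-methylcyclohexa-2,5-diene-1,4-dione | CC1=CC(=O)C=C(C/C=C(\C)CC/C=C(\C)CC/C=C2/CC[C@H](C(C)(C)O)OC2=O)C1=O | target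

**Summary**

Total steps: 8. Longest linear sequence: 5 steps (8 → 10 → 16 → 19 → 22 → 23; the chain branch 1 → 4 → 6 → 7 → 22 → 23 is equally long).

**Steps most likely to fail**

Step 5 is the riskiest. The dianion-derived cuprate may be poorly soluble and be protonated or attack the oxirane instead of the sulfonate carbon. If uncyclised epoxy acid meets acid on work-up, ring closure can drift to the tertiary oxirane carbon. The fallback makes the two bonds in separate routine operations, setting out from tosylate 10. Coupling with but-3-enylmagnesium bromide (Li2CuCl4 cat., THF, −30 °C) would give (S)-2,2-dimethyl-3-(pent-4-en-1-yl)oxirane F1. Ozonolysis (O3, CH2Cl2, −78 °C; Me2S) would give 4-[(2S)-3,3-dimethyloxiran-2-yl]butanal F2, and Pinnick oxidation (NaClO2, NaH2PO4, 2-methylbut-2-ene) would give 4-[(2S)-3,3-dimethyloxiran-2-yl]butanoic acid F3. K2CO3 in DMF at 50 °C would close (6R)-6-(2-hydroxypropan-2-yl)oxan-2-one F4 by the same 6-exo carboxylate opening. Silylation (Et3SiOTf, 2,6-lutidine) comes back to the route at 16.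

Step 6 is next. The oxygen-to-carbon phosphoryl shift may fail, or the amide base may attack the electron-poor phosphorus with loss of trifluoroethoxide. The fallback sets out from 16 and forms the C–P bond directly with a trivalent phosphorus electrophile. The lithium enolate would be phosphinylated with ClP(OPh)2 to diphenyl {(6R)-2-oxo-6-[2-(triethylsilyloxy)propan-2-yl]oxan-3-yl}phosphonite F5. Oxidation with t-BuOOH would give the diphenyl phosphonate F6. Its Ando-type (Z)-selective olefination with 7 (NaH, THF, −78 °C) comes back to the route at 21.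

Step 7 is third. Geometric control may erode through reversible addition, putting the chain trans to the carbonyl, or the aldehyde may be enolised by the base. The fallback sets out from 16 and 7 and sets the geometry by a stereospecific elimination instead of an olefination. The lithium enolate 17 of 16 (LiN(iPr)2, THF, −78 °C) would add to 7 through the chair transition state open to the ring-locked enolate, giving the anti β-hydroxy lactone F7. Mesylation (MsCl, Et3N) would give the methanesulfonate F8. Anti-periplanar elimination with DBU should then place chain and carbonyl cis and comes back to the route at 21.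

**Further compounds**

F1 | step 5 | (S)-2,2-dimethyl-3-(pent-4-en-1-yl)oxirane | C=CCCC[C@@H]1OC1(C)C
F2 | step 5 | 4-[(2S)-3,3-dimethyloxiran-2-yl]butanal | O=CCCC[C@@H]1OC1(C)C
F3 | step 5 | 4-[(2S)-3,3-dimethyloxiran-2-yl]butanoic acid | OC(=O)CCC[C@@H]1OC1(C)C
F4 | step 5 | (6R)-6-(2-hydroxypropan-2-yl)oxan-2-one | O=C1CCC[C@H](C(C)(C)O)O1
F5 | step 6 | diphenyl {(6R)-2-oxo-6-[2-(triethylsilyloxy)propan-2-yl]oxan-3-yl}phosphonite (C3 epimers) | O=C1C(P(Oc2ccccc2)Oc2ccccc2)CC[C@H](C(C)(C)O[Si](CC)(CC)CC)O1
F6 | step 6 | diphenyl {(6R)-2-oxo-6-[2-(triethylsilyloxy)propan-2-yl]oxan-3-yl}phosphonate (C3 epimers) | O=C1C(P(=O)(Oc2ccccc2)Oc2ccccc2)CC[C@H](C(C)(C)O[Si](CC)(CC)CC)O1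
F7 | step 7 | (6R)-3-[(4E,8E)-10-(2,5-dimethoxy-3-methylphenyl)-1-hydroxy-4,8-dimethyldeca-4,8-dien-1-yl]-6-[2-(triethylsilyloxy)propan-2-yl]oxan-2-one (anti at C3/C1′, these two centres not drawn) | COc1cc(C)c(OC)c(C/C=C(\C)CC/C=C(\C)CCC(O)C2CC[C@H](C(C)(C)O[Si](CC)(CC)CC)OC2=O)c1
F8 | step 7 | methanesulfonate of F7 | COc1cc(C)c(OC)c(C/C=C(\C)CC/C=C(\C)CCC(OS(C)(=O)=O)C2CC[C@H](C(C)(C)O[Si](CC)(CC)CC)OC2=O)c1
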